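**Retrosynthetic overview**
1. The pyridine ring closes last. The O-benzyl target comes from the 1-chloroisoquinoline (C1-methyl by Negishi coupling), which comes from the 3-methylisoquinolin-1(2H)-one, made from a 2-acetonylbenzoate and ammonia.
2. The 2-acetonylbenzoate comes from Claisen-type acylation of the benzylic anion of a 3-aryl-6-methylsalicylate (C4–C3 bond).
3. Key disconnection: the phenol ring comes from a γ-naphthyl acetoacetate and crotonaldehyde, by intermolecular Michael addition (C8a–C4a), aldol closure (C7–C6) and aromatisation. The biaryl axis is the former naphthyl–CH2 bond.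
4. The γ-naphthyl acetoacetate comes from the naphthylacetic acid and Meldrum's acid. That acid traces back to 1-bromo-4,5-dimethoxy-7-methylnaphthalene, made from 2-bromo-5-methoxybenzaldehyde and diethyl succinate (Stobbe condensation, ring closure).
5. Ring order: methyl-bearing naphthalene ring, then phenol ring, then pyridine ring.

Assumption: the SMILES has no stereodescriptor and no stereocentre. The 7,8'-axis is flanked only by OH, two H and one peri C–H, so it rotates freely at room temperature. There is no enantiomer to select and no stereocontrol is needed.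

**Step 1**
Reactants: 1 2-bromo-5-methoxybenzaldehyde; 2 diethyl succinate
Product: 3 (E)-4-(2-bromo-5-methoxyphenyl)-3-(ethoxycarbonyl)but-3-enoic acid
Conditions: NaOEt (1.5 equiv), EtOH, reflux; aq. HCl
Reagents that add atoms: none
Why: In this Stobbe condensation, aldol addition of the succinate enolate, lactonisation and eliminative ring opening give the half-ester, mainly as the E isomer with the aryl group cis to CH2CO2H as ring closure requires.

**Step 2**
Reactants: 3 (E)-4-(2-bromo-5-methoxyphenyl)-3-(ethoxycarbonyl)but-3-enoic acid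
Product: 4 ethyl 4-acetoxy-8-bromo-5-methoxy-2-naphthoate
Conditions: Ac2O, NaOAc, reflux
Reagents that add atoms: acetic anhydride, CC(=O)OC(C)=O
Why: Intramolecular Friedel–Crafts acylation through the mixed anhydride can only occur at the one free ortho position (bromine blocks the other, OMe activates this one), and the resulting naphthol is trapped as its acetate.

**Step 3**
Reactants: 4 ethyl 4-acetoxy-8-bromo-5-methoxy-2-naphthoate
Product: 5 ethyl 8-bromo-4-hydroxy-5-methoxy-2-naphthoate
Conditions: NaOEt (1.1 equiv), EtOH, 0 °C → rt; aq. HCl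
Reagents that add atoms: none
Why: Ethanolysis (transesterification) cleaves the reactive aryl acetate, while ethoxide exchange at the ethyl ester is degenerate.

**Step 4**
Reactants: 5 ethyl 8-bromo-4-hydroxy-5-methoxy-2-naphthoate
Product: 6 ethyl 8-bromo-4,5-dimethoxy-2-naphthoate
Conditions: MeI, K2CO3, acetone, reflux
Reagents that add atoms: iodomethane, CI
Why: Williamson ether synthesis on the naphtholate proceeds cleanly because nothing else in the molecule can be alkylated.

**Step 5**
Reactants: 6 ethyl 8-bromo-4,5-dimethoxy-2-naphthoate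
Product: 7 (8-bromo-4,5-dimethoxynaphthalen-2-yl)methanol
Conditions: LiAlH4, THF, 0 °C
Reagents that add atoms: none
Why: Hydride reduction of the ester to the primary alcohol is fast at 0 °C, where the aryl bromide is inert.

**Step 6**
Reactants: 7 (8-bromo-4,5-dimethoxynaphthalen-2-yl)methanol
Product: 8 1-bromo-7-(bromomethyl)-4,5-dimethoxynaphthalene
Conditions: CBr4, PPh3, CH2Cl2, 0 °C
Reagents that add atoms: tetrabromomethane, BrC(Br)(Br)Br
Why: The Appel reaction is neutral and releases no electrophilic bromine, so the electron-rich ring is not brominated.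

**Step 7**
Reactants: 8 1-bromo-7-(bromomethyl)-4,5-dimethoxynaphthalene
Product: 9 1-bromo-4,5-dimethoxy-7-methylnaphthalene
Conditions: LiEt3BH, THF, 0 °C
Reagents that add atoms: none
Why: SN2 hydride displacement at the benzylic bromide is very fast, and the aryl C–Br bond does not react under these conditions.

**Step 8**
Reactants: 9 1-bromo-4,5-dimethoxy-7-methylnaphthalene
Product: 10 ethyl 2-(4,5-dimethoxy-7-methylnaphthalen-1-yl)acetate
Conditions: Zn dust (Me3SiCl-activated), ethyl bromoacetate, THF, 40 °C; then 9, Pd[P(t-Bu)3]2 (3 mol %), THF, 65 °C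
Reagents that add atoms: ethyl bromoacetate, BrCC(=O)OCC
Why: In this Negishi-type coupling of a Reformatsky reagent (ester α-arylation), the bulky electron-rich phosphine lets zerovalent palladium insert into the electron-rich bromide.

**Step 9**
Reactants: 10 ethyl 2-(4,5-dimethoxy-7-methylnaphthalen-1-yl)acetate
Product: 11 2-(4,5-dimethoxy-7-methylnaphthalen-1-yl)acetic acid
Conditions: LiOH, THF/MeOH/H2O, rt; aq. HCl
Reagents that add atoms: lithium hydroxide, [Li+].[OH-]
Why: Saponification of an unhindered primary ester avoids acid and carbocations that could attack the electron-rich naphthalene.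

**Step 10**
Reactants: 11 2-(4,5-dimethoxy-7-methylnaphthalen-1-yl)acetic acid
Product: 13 ethyl 4-(4,5-dimethoxy-7-methylnaphthalen-1-yl)-3-oxobutanoate, via acyl Meldrum's acid 12 (not isolated)
Conditions: Meldrum's acid, dicyclohexylcarbodiimide, DMAP, CH2Cl2, 0 °C → rt; filter, acid wash, concentrate; EtOH, reflux
Reagents that add atoms: Meldrum's acid, CC1(C)OC(=O)CC(=O)O1; ethanol, CCO
Why: In this Oikawa–Yonemitsu β-keto ester synthesis, Claisen-type C-acylation of Meldrum's acid followed by ethanolysis with loss of acetone and CO2 is the standard homologation of arylacetic acids.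

**Step 11 (key step)**
Reactants: 13 ethyl 4-(4,5-dimethoxy-7-methylnaphthalen-1-yl)-3-oxobutanoate; 14 (E)-crotonaldehyde
Product: 17 ethyl 3-(4,5-dimethoxy-7-methylnaphthalen-1-yl)-6-methyl-2-oxocyclohex-3-ene-1-carboxylate, via Michael adduct 15 (not isolated), via aldol 16 (not isolated)
Conditions: 14 (1.3 equiv, slow addition), NaOEt (0.2 equiv), EtOH, 0 °C → rt; then TsOH·H2O (0.1 equiv), toluene, reflux, Dean–Stark
Reagents that add atoms: none
Why: Intermolecular Michael addition of the doubly activated carbon of 13 to the enal is followed by intramolecular aldol closure from the acidic benzylic ketone CH2 and acid dehydration (Robinson-type annulation), and the new stereocentres form as a racemic diastereomer mixture that step 12 erases.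

**Step 12**
Reactants: 17 ethyl 3-(4,5-dimethoxy-7-methylnaphthalen-1-yl)-6-methyl-2-oxocyclohex-3-ene-1-carboxylate
Product: 20 ethyl 3-(4,5-dimethoxy-7-methylnaphthalen-1-yl)-2-hydroxy-6-methylbenzoate, via selenide 18 (not isolated), via selenoxide 19 (not isolated)
Conditions: NaH, THF, 0 °C; PhSeCl, 0 °C; then H2O2 (30 % aq.), pyridine, CH2Cl2, 0 °C → rt
Reagents that add atoms: none
Why: α-Selenenylation occurs anti to the neighbouring methyl, so selenium lies syn to the ring C–H, and selenoxide syn-elimination then gives a dienone that tautomerises to the phenol without any electrophilic halogen that would attack the naphthalene.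

**Step 13**
Reactants: 20 ethyl 3-(4,5-dimethoxy-7-methylnaphthalen-1-yl)-2-hydroxy-6-methylbenzoate
Product: 21 ethyl 2-(benzyloxy)-3-(4,5-dimethoxy-7-methylnaphthalen-1-yl)-6-methylbenzoate
Conditions: BnBr, K2CO3, DMF, 60 °C
Reagents that add atoms: benzyl bromide, BrCc1ccccc1
Why: Williamson ether synthesis installs a benzyl group that is orthogonal to the two methyl ethers and survives LiN(iPr)2, POCl3 and organozinc reagents.

**Step 14**
Reactants: 21 ethyl 2-(benzyloxy)-3-(4,5-dimethoxy-7-methylnaphthalen-1-yl)-6-methylbenzoate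
Product: 22 ethyl 2-(benzyloxy)-3-(4,5-dimethoxy-7-methylnaphthalen-1-yl)-6-(2-oxopropyl)benzoate
Conditions: LiN(iPr)2 (commercial solution, 2.2 equiv), THF, −78 °C; MeC(O)N(OMe)Me, −78 → 0 °C; aq. HCl
Reagents that add atoms: N-methoxy-N-methylacetamide, CON(C)C(C)=O
Why: Lateral lithiation removes only the ester-activated ortho-methyl proton, and Claisen-type acylation by the Weinreb amide stops at the ketone because the chelated adduct survives until the quench.

**Step 15**
Reactants: 22 ethyl 2-(benzyloxy)-3-(4,5-dimethoxy-7-methylnaphthalen-1-yl)-6-(2-oxopropyl)benzoate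
Product: 23 8-(benzyloxy)-7-(4,5-dimethoxy-7-methylnaphthalen-1-yl)-3-methylisoquinolin-1(2H)-one
Conditions: NH4OAc (10 equiv), AcOH, 110 °C
Reagents that add atoms: ammonium acetate, CC(=O)[O-].[NH4+]
Why: Ammonia condenses with the ketone to an enamine whose nitrogen lactamises intramolecularly on the otherwise hindered ester, giving the aromatic isoquinolone.

**Step 16**
Reactants: 23 8-(benzyloxy)-7-(4,5-dimethoxy-7-methylnaphthalen-1-yl)-3-methylisoquinolin-1(2H)-one
Product: 24 8-(benzyloxy)-1-chloro-7-(4,5-dimethoxy-7-methylnaphthalen-1-yl)-3-methylisoquinoline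
Conditions: POCl3 (5 equiv), toluene, 100 °C, no DMF; ice-water work-up
Reagents that add atoms: phosphoryl chloride, O=P(Cl)(Cl)Cl
Why: Deoxychlorination of the lactam through its O-phosphorylated form is standard, aryl benzyl ethers tolerate POCl3, and leaving out DMF prevents Vilsmeier formylation of the naphthalene.

**Step 17**
Reactants: 24 8-(benzyloxy)-1-chloro-7-(4,5-dimethoxy-7-methylnaphthalen-1-yl)-3-methylisoquinoline
Product: 25 8-(benzyloxy)-7-(4,5-dimethoxy-7-methylnaphthalen-1-yl)-1,3-dimethylisoquinoline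
Conditions: MeZnCl (commercial THF solution, 2 equiv), Pd(PPh3)4 (5 mol %), THF, 65 °C
Reagents that add atoms: methylzinc chloride, C[Zn]Cl
Why: In this Negishi coupling the imidoyl-type C1–Cl bond adds readily to zerovalent palladium, and the small methyl group tolerates the peri benzyloxy substituent.

**Step 18**
Reactants: 25 8-(benzyloxy)-7-(4,5-dimethoxy-7-methylnaphthalen-1-yl)-1,3-dimethylisoquinoline
Product: 26 dioncophylleine D, 7-(4,5-dimethoxy-7-methylnaphthalen-1-yl)-1,3-dimethylisoquinolin-8-ol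
Conditions: H2 (1 atm), Pd/C (10 wt %), MeOH/EtOAc, rt
Reagents that add atoms: none
Why: Catalytic hydrogenolysis cleaves only the benzylic C–O bond, since the methyl ethers and the neutral isoquinoline ring are untouched at 1 atm without acid.

**Compound list**
1 | 2-bromo-5-methoxybenzaldehyde | COc1ccc(Br)c(C=O)c1 | starting material
2 | diethyl succinate | CCOC(=O)CCC(=O)OCC | starting material
3 | (E)-4-(2-bromo-5-methoxyphenyl)-3-(ethoxycarbonyl)but-3-enoic acid | CCOC(=O)/C(CC(=O)O)=C/c1cc(OC)ccc1Br | intermediate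
4 | ethyl 4-acetoxy-8-bromo-5-methoxy-2-naphthoate | CCOC(=O)c1cc(OC(C)=O)c2c(OC)ccc(Br)c2c1 | intermediate
5 | ethyl 8-bromo-4-hydroxy-5-methoxy-2-naphthoate | CCOC(=O)c1cc(O)c2c(OC)ccc(Br)c2c1 | intermediate
6 | ethyl 8-bromo-4,5-dimethoxy-2-naphthoate | CCOC(=O)c1cc(OC)c2c(OC)ccc(Br)c2c1 | intermediate
7 | (8-bromo-4,5-dimethoxynaphthalen-2-yl)methanol | OCc1cc(OC)c2c(OC)ccc(Br)c2c1 | intermediate
8 | 1-bromo-7-(bromomethyl)-4,5-dimethoxynaphthalene | BrCc1cc(OC)c2c(OC)ccc(Br)c2c1 | intermediate
9 | 1-bromo-4,5-dimethoxy-7-methylnaphthalene | Cc1cc(OC)c2c(OC)ccc(Br)c2c1 | intermediate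
10 | ethyl 2-(4,5-dimethoxy-7-methylnaphthalen-1-yl)acetate | CCOC(=O)Cc1ccc(OC)c2c(OC)cc(C)cc12 | intermediate
11 | 2-(4,5-dimethoxy-7-methylnaphthalen-1-yl)acetic acid | OC(=O)Cc1ccc(OC)c2c(OC)cc(C)cc12 | intermediate
12 | 5-[2-(4,5-dimethoxy-7-methylnaphthalen-1-yl)-1-hydroxyethylidene]-2,2-dimethyl-1,3-dioxane-4,6-dione (not isolated) | CC1(C)OC(=O)C(=C(O)Cc2ccc(OC)c3c(OC)cc(C)cc23)C(=O)O1 | intermediate
13 | ethyl 4-(4,5-dimethoxy-7-methylnaphthalen-1-yl)-3-oxobutanoate | CCOC(=O)CC(=O)Cc1ccc(OC)c2c(OC)cc(C)cc12 | intermediate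
14 | (E)-crotonaldehyde | C/C=C/C=O | starting material
15 | ethyl 2-[(4,5-dimethoxy-7-methylnaphthalen-1-yl)acetyl]-3-methyl-5-oxopentanoate (racemic diastereomer mixture, not isolated) | CCOC(=O)C(C(C)CC=O)C(=O)Cc1ccc(OC)c2c(OC)cc(C)cc12 | intermediate
16 | ethyl 3-(4,5-dimethoxy-7-methylnaphthalen-1-yl)-4-hydroxy-6-methyl-2-oxocyclohexane-1-carboxylate (racemic diastereomer mixture, not isolated) | CCOC(=O)C1C(C)CC(O)C(c2ccc(OC)c3c(OC)cc(C)cc23)C1=O | intermediate
17 | ethyl 3-(4,5-dimethoxy-7-methylnaphthalen-1-yl)-6-methyl-2-oxocyclohex-3-ene-1-carboxylate (racemic diastereomer mixture) | CCOC(=O)C1C(C)CC=C(c2ccc(OC)c3c(OC)cc(C)cc23)C1=O | intermediate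
18 | ethyl 3-(4,5-dimethoxy-7-methylnaphthalen-1-yl)-6-methyl-2-oxo-1-(phenylselanyl)cyclohex-3-ene-1-carboxylate (racemic, not isolated) | CCOC(=O)C1([Se]c2ccccc2)C(C)CC=C(c2ccc(OC)c3c(OC)cc(C)cc23)C1=O | intermediate
19 | ethyl 3-(4,5-dimethoxy-7-methylnaphthalen-1-yl)-6-methyl-2-oxo-1-(phenylseleninyl)cyclohex-3-ene-1-carboxylate (racemic, not isolated) | CCOC(=O)C1([Se](=O)c2ccccc2)C(C)CC=C(c2ccc(OC)c3c(OC)cc(C)cc23)C1=O | intermediate
20 | ethyl 3-(4,5-dimethoxy-7-methylnaphthalen-1-yl)-2-hydroxy-6-methylbenzoate | CCOC(=O)c1c(C)ccc(-c2ccc(OC)c3c(OC)cc(C)cc23)c1O | intermediate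
21 | ethyl 2-(benzyloxy)-3-(4,5-dimethoxy-7-methylnaphthalen-1-yl)-6-methylbenzoate | CCOC(=O)c1c(C)ccc(-c2ccc(OC)c3c(OC)cc(C)cc23)c1OCc1ccccc1 | intermediate
22 | ethyl 2-(benzyloxy)-3-(4,5-dimethoxy-7-methylnaphthalen-1-yl)-6-(2-oxopropyl)benzoate | CCOC(=O)c1c(CC(C)=O)ccc(-c2ccc(OC)c3c(OC)cc(C)cc23)c1OCc1ccccc1 | intermediate
23 | 8-(benzyloxy)-7-(4,5-dimethoxy-7-methylnaphthalen-1-yl)-3-methylisoquinolin-1(2H)-one | Cc1cc2ccc(-c3ccc(OC)c4c(OC)cc(C)cc34)c(OCc3ccccc3)c2c(=O)[nH]1 | intermediate
24 | 8-(benzyloxy)-1-chloro-7-(4,5-dimethoxy-7-methylnaphthalen-1-yl)-3-methylisoquinoline | Cc1cc2ccc(-c3ccc(OC)c4c(OC)cc(C)cc34)c(OCc3ccccc3)c2c(Cl)n1 | intermediate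
25 | 8-(benzyloxy)-7-(4,5-dimethoxy-7-methylnaphthalen-1-yl)-1,3-dimethylisoquinoline | Cc1cc2ccc(-c3ccc(OC)c4c(OC)cc(C)cc34)c(OCc3ccccc3)c2c(C)n1 | intermediate
26 | dioncophylleine D, 7-(4,5-dimethoxy-7-methylnaphthalen-1-yl)-1,3-dimethylisoquinolin-8-ol (no stereogenic element) | COc1ccc(-c2ccc3cc(C)nc(C)c3c2O)c2cc(C)cc(OC)c12 | target

**Step count**
Total steps: 18. Longest linear sequence: 18 steps (1 → 26).

**Steps most likely to fail, with fallbacks**

For step 8, the risk is slow insertion of palladium into an electron-rich, peri-hindered bromide while the Reformatsky reagent decays. The fallback replaces catalysis with polar organolithium chemistry. It sets out from 9 and comes back at 11.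
- Bromine–lithium exchange (n-BuLi, THF, −78 °C) gives (4,5-dimethoxy-7-methylnaphthalen-1-yl)lithium F1.
- F1 opens ethylene oxide (BF3·OEt2, −78 °C) to 2-(4,5-dimethoxy-7-methylnaphthalen-1-yl)ethan-1-ol F2.
- Dess–Martin periodinane (CH2Cl2, rt) gives 2-(4,5-dimethoxy-7-methylnaphthalen-1-yl)acetaldehyde F3.
- Pinnick oxidation (NaClO2, NaH2PO4, 2-methylbut-2-ene, t-BuOH/H2O) delivers acid 11.

For step 11, the highest risk, crotonaldehyde may polymerise or react in Knoevenagel fashion. The aldol closure must also bring a bulky naphthyl-bearing carbon onto the aldehyde. The fallback is a Lewis-acid [3+3] cycloaromatisation of the Chan–Brownbridge type. It sets out from 13 and comes back at 20, so step 12 is bypassed as well.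
- 13 is silylated (Me3SiCl, Et3N, toluene, rt) to ethyl 4-(4,5-dimethoxy-7-methylnaphthalen-1-yl)-3-(trimethylsilyloxy)but-2-enoate F4.
- Deprotonation and a second silylation (LiN(iPr)2, THF, −78 °C; Me3SiCl) give 1-ethoxy-4-(4,5-dimethoxy-7-methylnaphthalen-1-yl)-1,3-bis(trimethylsilyloxy)buta-1,3-diene F5.
- F5 is combined with commercial (E)-4-methoxybut-3-en-2-one and TiCl4 in CH2Cl2 (−78 °C → rt).
- The aryl-bearing diene terminus adds in Mukaiyama–Michael fashion to the methoxy-bearing carbon, and the central carbon closes on the ketone. Aromatisation gives 20 with the same regiochemistry.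

For step 17, the risk is that the peri benzyloxy group slows coupling at C1, or that chloride 24 forms poorly in step 16. The fallback brings in the C1 methyl as a nucleophile before nitrogen is introduced. It sets out from 22 and comes back at 25, bypassing 23 and 24.
- 22 is cyclised (TsOH, toluene, reflux) to 8-(benzyloxy)-7-(4,5-dimethoxy-7-methylnaphthalen-1-yl)-3-methyl-1H-isochromen-1-one F6.
- One equivalent of MeLi (THF, −78 °C) opens the lactone to 1-[2-acetyl-3-(benzyloxy)-4-(4,5-dimethoxy-7-methylnaphthalen-1-yl)phenyl]propan-2-one F7. Its hindered aryl ketone resists a second addition.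
- The 1,5-diketone condenses with NH4OAc in AcOH (80 °C) to give 25 directly.

**Further compounds**
F1 | step 8 | (4,5-dimethoxy-7-methylnaphthalen-1-yl)lithium | [Li]c1ccc(OC)c2c(OC)cc(C)cc12
F2 | step 8 | 2-(4,5-dimethoxy-7-methylnaphthalen-1-yl)ethan-1-ol | OCCc1ccc(OC)c2c(OC)cc(C)cc12
F3 | step 8 | 2-(4,5-dimethoxy-7-methylnaphthalen-1-yl)acetaldehyde | O=CCc1ccc(OC)c2c(OC)cc(C)cc12
F4 | step 11 | ethyl 4-(4,5-dimethoxy-7-methylnaphthalen-1-yl)-3-(trimethylsilyloxy)but-2-enoate (E/Z mixture) | CCOC(=O)C=C(Cc1ccc(OC)c2c(OC)cc(C)cc12)O[Si](C)(C)C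
F5 | step 11 | 1-ethoxy-4-(4,5-dimethoxy-7-methylnaphthalen-1-yl)-1,3-bis(trimethylsilyloxy)buta-1,3-diene (isomer mixture) | CCOC(O[Si](C)(C)C)=CC(O[Si](C)(C)C)=Cc1ccc(OC)c2c(OC)cc(C)cc12
F6 | step 17 | 8-(benzyloxy)-7-(4,5-dimethoxy-7-methylnaphthalen-1-yl)-3-methyl-1H-isochromen-1-one | Cc1cc2ccc(-c3ccc(OC)c4c(OC)cc(C)cc34)c(OCc3ccccc3)c2c(=O)o1
F7 | step 17 | 1-[2-acetyl-3-(benzyloxy)-4-(4,5-dimethoxy-7-methylnaphthalen-1-yl)phenyl]propan-2-one | CC(=O)Cc1ccc(-c2ccc(OC)c3c(OC)cc(C)cc23)c(OCc2ccccc2)c1C(C)=O
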